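**Plan**
- Retrosynthesis first removes the MOM ether from the ring B phenol, then opens ring A at C1–C2 and C5–C6.
- Ring A carries the acyl group on C1, hydroxyls on C2 and C4, the prenyl group on C5 and hydrogen on C6. C2–C5 therefore map onto a 1-methoxy-1,3-bis(silyloxy)diene with the prenyl group on its terminus, and C1/C6 onto the α/β carbons of a terminal aryl ynone.
- The diene is cut at the prenyl–chain bond: γ-prenylation of the methyl acetoacetate dianion, then two silylations.
- The ynone is cut at carbinol–alkyne, aryl–CHO and aryl–prenyl: 3-bromophenol, MOM protection, directed ortho-metalation/prenylation, formylation, ethynyl Grignard addition, MnO2 oxidation.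
- Forward, ring B is present from the start, ring A is created in the convergent benzannulation, and MOM cleavage ends the route.
- The target has no stereocentre; the transient ones (propargylic carbinol, cycloadduct) are erased by oxidation and aromatisation.

Key step: step 9

Assumption: the silyloxy triene is used as the mixture of double-bond isomers that forms, because all of them converge on the same aromatic ring. "Prenyl" means 3-methylbut-2-en-1-yl throughout.

**Route**

Step 1
Reactants: 1 methyl acetoacetate, 2 prenyl bromide (1-bromo-3-methylbut-2-ene)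
Product: 4 methyl 7-methyl-3-oxooct-6-enoate, via dilithium dianion of methyl acetoacetate 3 (not isolated)
Conditions: LDA (2.2 equiv), THF, 0 °C; 2, 0 °C → rt; then aq. HCl
Reagents that add atoms: none
Why: γ-Alkylation of a β-keto ester dianion: the more basic terminal carbanion of 3 should attack the primary carbon of the allylic bromide, leaving the stabilised enolate untouched.

Step 2
Reactants: 4 methyl 7-methyl-3-oxooct-6-enoate
Product: 5 methyl 7-methyl-3-(trimethylsilyloxy)octa-2,6-dienoate (mixture of geometric isomers)
Conditions: TMSCl, Et3N, toluene, rt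
Reagents that add atoms: chlorotrimethylsilane, C[Si](C)(C)Cl
Why: Soft enolisation and O-silylation of the β-keto ester gives the enol silyl ether, the usual first stage on the way to 1-alkoxy-1,3-bis(silyloxy)-1,3-dienes.

Step 3
Reactants: 5 methyl 7-methyl-3-(trimethylsilyloxy)octa-2,6-dienoate
Product: 7 1-methoxy-7-methyl-1,3-bis(trimethylsilyloxy)octa-1,3,6-triene (mixture of geometric isomers), via lithium dienolate of ester 6 (not isolated)
Conditions: LDA, THF, −78 °C; TMSCl, −78 °C → rt; salts filtered off under argon, used crude
Reagents that add atoms: chlorotrimethylsilane, C[Si](C)(C)Cl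
Why: Kinetic γ-deprotonation by LDA gives the extended ester dienolate, which chlorotrimethylsilane should trap on oxygen (O-silylation of an ester enolate) to give the moisture-sensitive silyl ketene acetal diene.

Step 4
Reactants: 8 3-bromophenol
Product: 9 1-bromo-3-(methoxymethoxy)benzene
Conditions: MOMCl, i-Pr2NEt, CH2Cl2, 0 °C → rt
Reagents that add atoms: chloromethyl methyl ether, COCCl
Why: O-Alkylation of the phenol gives the MOM acetal, which protects the oxygen and acts as the directing group for the next step.

Step 5
Reactants: 9 1-bromo-3-(methoxymethoxy)benzene, 2 prenyl bromide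
Product: 12 1-bromo-3-(methoxymethoxy)-2-(3-methylbut-2-en-1-yl)benzene, via 2-bromo-6-(methoxymethoxy)phenyllithium 10 (not isolated), via 2-bromo-6-(methoxymethoxy)phenylcopper 11 (not isolated)
Conditions: LDA, THF, −78 °C; CuBr·SMe2, −78 °C; 2, −78 → 0 °C
Reagents that add atoms: none
Why: Directed ortho-metalation: the amide base should remove the most acidic ring proton, flanked by bromine and the coordinating MOM ether, without bromine–lithium exchange, and the aryl copper formed by transmetalation should undergo copper-mediated allylic substitution at the primary carbon of prenyl bromide while being too stable to lose metal bromide to an aryne.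

Step 6
Reactants: 12 1-bromo-3-(methoxymethoxy)-2-(3-methylbut-2-en-1-yl)benzene
Product: 14 3-(methoxymethoxy)-2-(3-methylbut-2-en-1-yl)benzaldehyde, via 3-(methoxymethoxy)-2-prenylphenyllithium 13 (not isolated)
Conditions: n-BuLi, THF, −78 °C; DMF, −78 °C → rt; then H2O
Reagents that add atoms: N,N-dimethylformamide, CN(C)C=O
Why: Bromine–lithium exchange is fast at −78 °C, and formylation of the aryllithium with DMF gives the aldehyde after hydrolysis of the hemiaminal salt; the MOM ether and the alkene are inert.

Step 7
Reactants: 14 3-(methoxymethoxy)-2-(3-methylbut-2-en-1-yl)benzaldehyde, 15 ethynylmagnesium bromide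
Product: 16 1-[3-(methoxymethoxy)-2-(3-methylbut-2-en-1-yl)phenyl]prop-2-yn-1-ol (racemic)
Conditions: 15 (0.5 M in THF), THF, 0 °C → rt; then H2O
Reagents that add atoms: none
Why: Grignard addition of the acetylide to the aldehyde gives the propargylic alcohol; the new carbinol centre is formed as the racemate and is removed in the next step.

Step 8
Reactants: 16 1-[3-(methoxymethoxy)-2-(3-methylbut-2-en-1-yl)phenyl]prop-2-yn-1-ol
Product: 17 1-[3-(methoxymethoxy)-2-(3-methylbut-2-en-1-yl)phenyl]prop-2-yn-1-one
Conditions: MnO2, CH2Cl2, rt
Reagents that add atoms: none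
Why: MnO2 oxidation of an activated (benzylic and propargylic) alcohol gives the terminal ynone under neutral conditions that spare the acetal and the trisubstituted alkene.

Step 9
Reactants: 7 1-methoxy-7-methyl-1,3-bis(trimethylsilyloxy)octa-1,3,6-triene, 17 1-[3-(methoxymethoxy)-2-(3-methylbut-2-en-1-yl)phenyl]prop-2-yn-1-one
Product: 19 (2,4-dihydroxy-5-prenylphenyl)[3-(methoxymethoxy)-2-prenylphenyl]methanone, via cyclohexa-1,4-diene cycloadduct 18 (not isolated)
Conditions: 7 (1.5 equiv), toluene, 0 → 50 °C; then 0.5 M aq. HCl, THF, 0 °C, short contact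
Reagents that add atoms: none
Why: Bond formation should begin between the nucleophilic, prenyl-substituted terminus (C4) of triene 7 and the terminal alkyne carbon of 17, and the allenolate that develops then bonds through its α-carbon to the ketene acetal carbon, so that cyclohexa-1,4-diene 18 arises by a polar, highly asynchronous [4+2] cycloaddition. The closest known reaction type is the Diels–Alder benzannulation of 1-alkoxy-1,3-bis(silyloxy)-1,3-dienes with alkynyl ketones, which gives acylresorcinols. Ring A closes as a six-membered carbocycle in the [4+2] mode (four diene carbons plus two alkyne carbons), which in the stepwise limit is a 6-endo attack of the allenolate carbon on the far terminus of the dioxygenated allyl cation. Cold dilute acid then cleaves the two trimethylsilyl ethers and expels methanol from the doubly allylic mixed ketal, and the dienone tautomerises through the hydrogen on the prenyl-bearing carbon to the resorcinol; the two sp3 centres of 18 vanish on aromatisation, so no stereocentre needs control. The selectivity required is regiochemical, the acyl-bearing alkyne carbon joining the acetal carbon, and it is secured by pairing the largest HOMO coefficient (diene C4) with the largest LUMO coefficient (ynone β-carbon). The brief acid contact at 0 °C is chosen so that the aryl MOM ether and both prenyl groups survive.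

Step 10
Reactants: 19 (2,4-dihydroxy-5-prenylphenyl)[3-(methoxymethoxy)-2-prenylphenyl]methanone
Product: 20 cudraphenone B, (2,4-dihydroxy-5-prenylphenyl)(3-hydroxy-2-prenylphenyl)methanone
Conditions: HCl (about 1 M) in MeOH, rt
Reagents that add atoms: none
Why: Acid-catalysed acetal exchange with methanol removes the MOM group; dilute acid at room temperature is the usual way to do this next to ortho-prenyl phenols and should leave the trisubstituted alkenes alone.

**Compound list**

1 | methyl acetoacetate | COC(=O)CC(C)=O | starting material
2 | prenyl bromide (1-bromo-3-methylbut-2-ene) | CC(C)=CCBr | starting material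
3 | dilithium dianion of methyl acetoacetate | [Li+].[Li+].C=C([O-])C=C([O-])OC | intermediate
4 | methyl 7-methyl-3-oxooct-6-enoate | COC(=O)CC(=O)CCC=C(C)C | intermediate
5 | methyl 7-methyl-3-(trimethylsilyloxy)octa-2,6-dienoate (geometric isomers) | COC(=O)C=C(O[Si](C)(C)C)CCC=C(C)C | intermediate
6 | lithium dienolate of ester 5 | [Li+].COC([O-])=CC(O[Si](C)(C)C)=CCC=C(C)C | intermediate
7 | 1-methoxy-7-methyl-1,3-bis(trimethylsilyloxy)octa-1,3,6-triene (geometric isomers) | COC(O[Si](C)(C)C)=CC(O[Si](C)(C)C)=CCC=C(C)C | intermediate
8 | 3-bromophenol | Oc1cccc(Br)c1 | starting material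
9 | 1-bromo-3-(methoxymethoxy)benzene | COCOc1cccc(Br)c1 | intermediate
10 | 2-bromo-6-(methoxymethoxy)phenyllithium | [Li]c1c(Br)cccc1OCOC | intermediate
11 | 2-bromo-6-(methoxymethoxy)phenylcopper | [Cu]c1c(Br)cccc1OCOC | intermediate
12 | 1-bromo-3-(methoxymethoxy)-2-(3-methylbut-2-en-1-yl)benzene | COCOc1cccc(Br)c1CC=C(C)C | intermediate
13 | 3-(methoxymethoxy)-2-(3-methylbut-2-en-1-yl)phenyllithium | [Li]c1cccc(OCOC)c1CC=C(C)C | intermediate
14 | 3-(methoxymethoxy)-2-(3-methylbut-2-en-1-yl)benzaldehyde | COCOc1cccc(C=O)c1CC=C(C)C | intermediate
15 | ethynylmagnesium bromide | C#C[Mg]Br | starting material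
16 | 1-[3-(methoxymethoxy)-2-(3-methylbut-2-en-1-yl)phenyl]prop-2-yn-1-ol (racemic) | C#CC(O)c1cccc(OCOC)c1CC=C(C)C | intermediate
17 | 1-[3-(methoxymethoxy)-2-(3-methylbut-2-en-1-yl)phenyl]prop-2-yn-1-one | C#CC(=O)c1cccc(OCOC)c1CC=C(C)C | intermediate
18 | cyclohexa-1,4-diene cycloadduct (1-methoxy-1,3-bis(trimethylsilyloxy)-4-prenyl ring carrying the aroyl group on C6; mixture of diastereomers) | COC1(O[Si](C)(C)C)C=C(O[Si](C)(C)C)C(CC=C(C)C)C=C1C(=O)c1cccc(OCOC)c1CC=C(C)C | intermediate
19 | (2,4-dihydroxy-5-prenylphenyl)[3-(methoxymethoxy)-2-prenylphenyl]methanone | CC(C)=CCc1cc(C(=O)c2cccc(OCOC)c2CC=C(C)C)c(O)cc1O | intermediate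
20 | cudraphenone B | CC(C)=CCc1cc(C(=O)c2cccc(O)c2CC=C(C)C)c(O)cc1O | target

**Count**

Total: 10 steps. Longest linear sequence: 7 steps (8 → 9 → 12 → 14 → 16 → 17 → 19 → 20). Triene 7 is made in 3 steps on a side branch and joins at step 9.

**Steps most likely to fail**

1. Step 9. The diene may add to the ynone in a conjugate sense without closing the ring, the silyl ketene acetal may be protodesilylated before it reacts, or the terminal ynone may oligomerise, so that ring A does not form cleanly. Fallback: ring A is taken from an existing arene and joined to ring B at the carbonyl carbon. Commercial 4,6-dibromoresorcinol (Oc1cc(O)c(Br)cc1Br) is protected with MOMCl and i-Pr2NEt to give 1,5-dibromo-2,4-bis(methoxymethoxy)benzene F1. Exchange of one bromine with n-BuLi at −78 °C gives 5-bromo-2,4-bis(methoxymethoxy)phenyllithium F2, which is alkylated with 2 to give 1-bromo-2,4-bis(methoxymethoxy)-5-(3-methylbut-2-en-1-yl)benzene F3. A second exchange gives 2,4-bis(methoxymethoxy)-5-(3-methylbut-2-en-1-yl)phenyllithium F4, which adds to aldehyde 14 to give [2,4-bis(methoxymethoxy)-5-prenylphenyl][3-(methoxymethoxy)-2-prenylphenyl]methanol F5. MnO2 oxidation should give [2,4-bis(methoxymethoxy)-5-prenylphenyl][3-(methoxymethoxy)-2-prenylphenyl]methanone F6, and HCl in MeOH at rt removes the three MOM groups. This fallback sets out from 14 and returns to the route at 20.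

2. Step 5. The ortho-bromo aryllithium may lose lithium bromide to an aryne, the bromine may migrate (halogen dance), or the aryl copper may attack the tertiary end of the allyl system and give the 1,1-dimethylallyl isomer. Fallback: the C2 side chain is installed by sigmatropic rearrangement instead of metalation. 3-Bromophenol 8 is O-allylated (allyl bromide, K2CO3, acetone) to allyl 3-bromophenyl ether F7. Aromatic Claisen rearrangement (N,N-diethylaniline, about 200 °C) should give 2-allyl-3-bromophenol F8, after chromatographic separation from the regioisomer formed by migration to the other ortho position. MOM protection gives 2-allyl-1-bromo-3-(methoxymethoxy)benzene F9, and cross-metathesis with 2-methylbut-2-ene (second-generation Grubbs catalyst, CH2Cl2, 40 °C) converts the allyl into the prenyl group. This fallback sets out from 8 and returns to the route at 12.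

3. Step 10. The acid that cleaves the MOM acetal may also protonate a prenyl double bond, after which a neighbouring phenol (above all the electron-rich C4 hydroxyl of ring A) closes to a 2,2-dimethylchroman, or the alkene adds solvent. Fallback: the acetal is exchanged for a silyl ether before the rings are joined, so that the endgame needs only fluoride. Aldehyde 14 is deprotected with aq. HCl in THF to 3-hydroxy-2-(3-methylbut-2-en-1-yl)benzaldehyde F10, a single electron-poor phenol that should be far less prone to cyclise. It is silylated (TBSCl, imidazole, DMF) to 3-(tert-butyldimethylsilyloxy)-2-(3-methylbut-2-en-1-yl)benzaldehyde F11, treated with 15 to give 1-[3-(tert-butyldimethylsilyloxy)-2-prenylphenyl]prop-2-yn-1-ol F12, and oxidised with MnO2 to 1-[3-(tert-butyldimethylsilyloxy)-2-prenylphenyl]prop-2-yn-1-one F13. Cycloaddition with triene 7 under the conditions of step 9 gives the tris-silylated cyclohexa-1,4-diene cycloadduct F14, and work-up with TBAF in THF removes all three silyl groups with loss of methanol. This fallback sets out from 14 and returns to the route at 20.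

**Further compounds**

F1 | step 9 | 1,5-dibromo-2,4-bis(methoxymethoxy)benzene | COCOc1cc(OCOC)c(Br)cc1Br
F2 | step 9 | 5-bromo-2,4-bis(methoxymethoxy)phenyllithium | [Li]c1cc(Br)c(OCOC)cc1OCOC
F3 | step 9 | 1-bromo-2,4-bis(methoxymethoxy)-5-(3-methylbut-2-en-1-yl)benzene | COCOc1cc(OCOC)c(CC=C(C)C)cc1Br
F4 | step 9 | 2,4-bis(methoxymethoxy)-5-(3-methylbut-2-en-1-yl)phenyllithium | [Li]c1cc(CC=C(C)C)c(OCOC)cc1OCOC
F5 | step 9 | [2,4-bis(methoxymethoxy)-5-prenylphenyl][3-(methoxymethoxy)-2-prenylphenyl]methanol (racemic) | COCOc1cc(OCOC)c(CC=C(C)C)cc1C(O)c1cccc(OCOC)c1CC=C(C)C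
F6 | step 9 | [2,4-bis(methoxymethoxy)-5-prenylphenyl][3-(methoxymethoxy)-2-prenylphenyl]methanone | COCOc1cc(OCOC)c(CC=C(C)C)cc1C(=O)c1cccc(OCOC)c1CC=C(C)C
F7 | step 5 | allyl 3-bromophenyl ether | C=CCOc1cccc(Br)c1
F8 | step 5 | 2-allyl-3-bromophenol | C=CCc1c(O)cccc1Br
F9 | step 5 | 2-allyl-1-bromo-3-(methoxymethoxy)benzene | C=CCc1c(Br)cccc1OCOC
F10 | step 10 | 3-hydroxy-2-(3-methylbut-2-en-1-yl)benzaldehyde | O=Cc1cccc(O)c1CC=C(C)C
F11 | step 10 | 3-(tert-butyldimethylsilyloxy)-2-(3-methylbut-2-en-1-yl)benzaldehyde | CC(C)=CCc1c(C=O)cccc1O[Si](C)(C)C(C)(C)C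
F12 | step 10 | 1-[3-(tert-butyldimethylsilyloxy)-2-prenylphenyl]prop-2-yn-1-ol (racemic) | C#CC(O)c1cccc(O[Si](C)(C)C(C)(C)C)c1CC=C(C)C
F13 | step 10 | 1-[3-(tert-butyldimethylsilyloxy)-2-prenylphenyl]prop-2-yn-1-one | C#CC(=O)c1cccc(O[Si](C)(C)C(C)(C)C)c1CC=C(C)C
F14 | step 10 | tris-silylated cyclohexa-1,4-diene cycloadduct (mixture of diastereomers) | COC1(O[Si](C)(C)C)C=C(O[Si](C)(C)C)C(CC=C(C)C)C=C1C(=O)c1cccc(O[Si](C)(C)C(C)(C)C)c1CC=C(C)C
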